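**Retrosynthetic overview**
- The α-methylene-γ-butyrolactone is opened last, at the bond between its C3 (the carbon bearing the exocyclic CH2) and its ring CH2 (C4). This leads back to a 2-bromoacrylate ester of a secondary methyl carbinol.
- Enabling feature: lactone C4 is an unsubstituted CH2 bonded only to the stereogenic C5–O carbon. In the open ester it is the C-methyl group of an (S)-alkan-2-ol. Its primary C–H bonds lie five atoms from the acrylate α-carbon, so C–H palladation through a six-membered palladacycle can close the five-membered ring without any leaving group on that carbon.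
- The aryl ether C–O bond comes from a Mitsunobu reaction of 7-hydroxy-8-methoxycoumarin. The (2R,3R)-oxirane comes from Sharpless epoxidation of an E-allylic alcohol. The E-alkene and its CH2OH come from methylalumination/hydroxymethylation of (S)-pent-4-yn-2-ol, which supplies the carbinol stereocentre from the chiral pool.
- Ring order: the coumarin is bought, the oxirane is made in step 2, and the lactone is closed last in step 5.

Key step: step 5

Assumption: (S)-pent-4-yn-2-ol and 7-hydroxy-8-methoxycoumarin are taken as catalogue compounds; if needed, each should be one step away, from (S)-propylene oxide with lithium acetylide and from 2-methoxyresorcinol by a Pechmann-type condensation.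

**Route**

Step 1
Reactants: 1 (2S)-pent-4-yn-2-ol
Product: 4 (2E,5S)-3-methylhex-2-ene-1,5-diol, via alkenylalane 2 (not isolated), via lithium alanate 3 (not isolated)
Conditions: Me3Al (3 equiv), Cp2ZrCl2 (0.25 equiv), CH2Cl2, 0 °C to rt; volatiles removed; n-BuLi, THF–hexane, −78 to 0 °C; (CH2O)n, rt; aq. potassium sodium tartrate (KNaC4H4O6)
Reagents that add atoms: trimethylaluminium C[Al](C)C; formaldehyde (as paraformaldehyde) C=O
Why: Negishi zirconium-catalysed methylalumination adds methyl and aluminium syn across the terminal alkyne (methyl to the internal carbon), which fixes the E-trisubstituted alkene, and the derived alanate is hydroxymethylated by formaldehyde with retention of alkene geometry; the carbinol stereocentre is not involved.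

Step 2
Reactants: 4 (2E,5S)-3-methylhex-2-ene-1,5-diol
Product: 5 (2S)-1-[(2R,3R)-3-(hydroxymethyl)-2-methyloxiran-2-yl]propan-2-ol
Conditions: Ti(OiPr)4 (10 mol %), D-(−)-diethyl tartrate (12 mol %), t-BuOOH (2 equiv), 4 Å MS, CH2Cl2, −20 °C
Reagents that add atoms: tert-butyl hydroperoxide CC(C)(C)OO
Why: Catalytic Sharpless asymmetric epoxidation, in which the primary allylic hydroxyl binds the titanium tartrate and D-(−)-diethyl tartrate directs oxygen to the face that gives the (2R,3R)-epoxide, as it does for geraniol; the homoallylic secondary hydroxyl should react far more slowly, and the E geometry puts the two CH2 substituents trans on the oxirane.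

Step 3
Reactants: 5 (2S)-1-[(2R,3R)-3-(hydroxymethyl)-2-methyloxiran-2-yl]propan-2-ol, 6 7-hydroxy-8-methoxy-2H-chromen-2-one
Product: 7 7-{[(2R,3R)-3-[(2S)-2-hydroxypropyl]-3-methyloxiran-2-yl]methoxy}-8-methoxy-2H-chromen-2-one
Conditions: PPh3, DIAD, THF, 0 °C to rt
Reagents that add atoms: none
Why: Mitsunobu etherification, in which the acidic 7-hydroxyl of the coumarin displaces the oxyphosphonium of the less hindered primary epoxy alcohol by SN2 at CH2, so no stereocentre is touched and the secondary hydroxyl should remain free.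

Step 4
Reactants: 7 7-{[(2R,3R)-3-[(2S)-2-hydroxypropyl]-3-methyloxiran-2-yl]methoxy}-8-methoxy-2H-chromen-2-one, 8 2,3-dibromopropanoyl chloride
Product: 10 (2S)-1-[(2R,3R)-3-{[(8-methoxy-2-oxo-2H-chromen-7-yl)oxy]methyl}-2-methyloxiran-2-yl]propan-2-yl 2-bromoprop-2-enoate, via dibromopropanoate 9 (not isolated)
Conditions: Et3N (2.5 equiv), CH2Cl2, −20 to 0 °C
Reagents that add atoms: none
Why: O-Acylation of the secondary alcohol by the acid chloride followed by in-flask E1cB loss of HBr from the 2,3-dibromopropanoate (α-hydrogen removed, β-bromide expelled) is the standard entry to 2-bromoacrylates, and acylation at oxygen retains the carbinol configuration.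

Step 5
Reactants: 10 (2S)-1-[(2R,3R)-3-{[(8-methoxy-2-oxo-2H-chromen-7-yl)oxy]methyl}-2-methyloxiran-2-yl]propan-2-yl 2-bromoprop-2-enoate
Product: 11 8-methoxy-7-{[(2R,3R)-3-methyl-3-{[(2S)-4-methylidene-5-oxooxolan-2-yl]methyl}oxiran-2-yl]methoxy}-2H-chromen-2-one
Conditions: Pd2(dba)3 (5 mol %), PCy3 (20 mol %), KOPiv (30 mol %), K2CO3 (1.5 equiv), BHT (10 mol %), mesitylene, 130 °C, slow addition of 10 at high dilution
Reagents that add atoms: none
Why: Proposed new method: zerovalent palladium inserts into the activated C(sp2)–Br bond, bromide is exchanged for pivalate, and carboxylate-assisted concerted metalation–deprotonation of the C-methyl group on the carbinol carbon gives a six-membered oxapalladacycle (Pd, Cα, C=O, O, CH, CH2) whose C(sp2)–C(sp3) reductive elimination forms the Cα–CH2 bond; the closest known reaction type is the zerovalent-palladium-catalysed intramolecular C(sp3)–H alkenylation of N-alkyl 2-bromoalk-2-enamides to α-alkylidene-γ-lactams, extended here to an ester tether and to the parent 2-bromoacrylate. The five-membered lactone is thus closed by ring contraction of the six-membered palladacycle and not by a Baldwin-type attack, so the 5-(enolendo)-exo-tet restriction that blocks enolate alkylation at this bond does not apply. No stereocentre is made: the carbinol stereocentre is a spectator and the exocyclic methylene is already in place. The step needs methyl over methylene C–H selectivity, which the known preference of carboxylate-assisted palladation for primary C–H bonds and the neopentyl-like position of the competing CH2 next to the quaternary oxirane carbon should secure; it also needs intramolecular C–H activation to outrun Heck-type coupling to the coumarin C3=C4 bond or to a second acrylate, which slow addition at high dilution and the absence of any alkene within reach (the chain alkene is already an epoxide) should secure. The main cost is that the ester must reach its s-cis rotamer, which is why a high temperature and a long-lived vinylpalladium pivalate are chosen.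

**Compound list**
1 | (2S)-pent-4-yn-2-ol | C[C@H](O)CC#C | starting material
2 | [(1E,4S)-4-(dimethylalumanyloxy)-2-methylpent-1-en-1-yl]dimethylalumane | C[C@H](O[Al](C)C)C/C(C)=C/[Al](C)C | intermediate
3 | lithium butyl[(1E,4S)-4-(dimethylalumanyloxy)-2-methylpent-1-en-1-yl]dimethylaluminate | [Li+].C[C@H](O[Al](C)C)C/C(C)=C/[Al-](C)(C)CCCC | intermediate
4 | (2E,5S)-3-methylhex-2-ene-1,5-diol | C[C@H](O)C/C(C)=C/CO | intermediate
5 | (2S)-1-[(2R,3R)-3-(hydroxymethyl)-2-methyloxiran-2-yl]propan-2-ol | C[C@H](O)C[C@@]1(C)O[C@@H]1CO | intermediate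
6 | 7-hydroxy-8-methoxy-2H-chromen-2-one | Oc1ccc2ccc(=O)oc2c1OC | starting material
7 | 7-{[(2R,3R)-3-[(2S)-2-hydroxypropyl]-3-methyloxiran-2-yl]methoxy}-8-methoxy-2H-chromen-2-one | C[C@H](O)C[C@@]1(C)O[C@@H]1COc1ccc2ccc(=O)oc2c1OC | intermediate
8 | 2,3-dibromopropanoyl chloride (racemic) | O=C(Cl)C(Br)CBr | starting material
9 | (2S)-1-[(2R,3R)-3-{[(8-methoxy-2-oxo-2H-chromen-7-yl)oxy]methyl}-2-methyloxiran-2-yl]propan-2-yl 2,3-dibromopropanoate (both epimers at CHBr) | C[C@H](OC(=O)C(Br)CBr)C[C@@]1(C)O[C@@H]1COc1ccc2ccc(=O)oc2c1OC | intermediate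
10 | (2S)-1-[(2R,3R)-3-{[(8-methoxy-2-oxo-2H-chromen-7-yl)oxy]methyl}-2-methyloxiran-2-yl]propan-2-yl 2-bromoprop-2-enoate | C[C@H](OC(=O)C(Br)=C)C[C@@]1(C)O[C@@H]1COc1ccc2ccc(=O)oc2c1OC | intermediate
11 | 8-methoxy-7-{[(2R,3R)-3-methyl-3-{[(2S)-4-methylidene-5-oxooxolan-2-yl]methyl}oxiran-2-yl]methoxy}-2H-chromen-2-one | C=C1C[C@@H](C[C@@]2(C)O[C@@H]2COc2ccc3ccc(=O)oc3c2OC)OC1=O | target

**Step count and risks**
Total step count: 5. Longest linear sequence: 5 steps (from 1).

Steps most likely to fail:

1. Step 5 (Proposed new method). The ester may not populate the s-cis rotamer that palladation needs. Protodebromination, Heck-type oligomerisation of the bromoacrylate, or migration of the exocyclic double bond into the ring could then outrun C–H activation. The fallback uses known chemistry and builds the lactone through a different bond (carbonyl 2-(alkoxycarbonyl)allylation, then O-acylation). It sets out from coumarin 6 and comes back at target 11. 4-[(tert-Butyldimethylsilyl)oxy]but-1-yne is taken through the same methylalumination–formaldehyde sequence as in step 1 to (2E)-5-[(tert-butyldimethylsilyl)oxy]-3-methylpent-2-en-1-ol F1. Sharpless epoxidation with D-(−)-diethyl tartrate should give [(2R,3R)-3-{2-[(tert-butyldimethylsilyl)oxy]ethyl}-3-methyloxiran-2-yl]methanol F2. Mitsunobu coupling with 6 should give 7-{[(2R,3R)-3-{2-[(tert-butyldimethylsilyl)oxy]ethyl}-3-methyloxiran-2-yl]methoxy}-8-methoxy-2H-chromen-2-one F3. Bu4NF should free 7-{[(2R,3R)-3-(2-hydroxyethyl)-3-methyloxiran-2-yl]methoxy}-8-methoxy-2H-chromen-2-one F4. NaHCO3-buffered Dess–Martin oxidation should give 2-[(2R,3R)-3-{[(8-methoxy-2-oxo-2H-chromen-7-yl)oxy]methyl}-2-methyloxiran-2-yl]acetaldehyde F5, to be used at once. A chromium-catalysed enantioselective Nozaki–Hiyama–Kishi-type allylation with ethyl 2-(bromomethyl)acrylate (CrCl2, chiral carbazole-bis(oxazoline) ligand, Mn, Cp2ZrCl2, THF) should give ethyl (4S)-4-hydroxy-5-[(2R,3R)-3-{[(8-methoxy-2-oxo-2H-chromen-7-yl)oxy]methyl}-2-methyloxiran-2-yl]-2-methylidenepentanoate F6, with the ligand enantiomer chosen to deliver the (4S)-carbinol. F6 should lactonise on silica or with catalytic pyridinium tosylate to 11.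

2. Step 1. Hydroxymethylation of the alanate may be incomplete in the presence of the aluminium alkoxide, so that protonolysis to the 1,1-disubstituted alkene competes. The fallback introduces the CH2OH carbon as carbon monoxide on an isolated vinyl iodide. It sets out from 1 and comes back at 4. The same methylalumination is quenched with iodine (THF, −30 °C) to give (2S,4E)-5-iodo-4-methylpent-4-en-2-ol F7. Palladium-catalysed methoxycarbonylation (PdCl2(PPh3)2, CO, MeOH, Et3N, 60 °C) should give methyl (2E,5S)-5-hydroxy-3-methylhex-2-enoate F8; the E geometry keeps the hydroxyl from closing onto the acylpalladium. Reduction with i-Bu2AlH (CH2Cl2, −78 °C) should give 4.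

3. Step 2. The free secondary hydroxyl may compete for titanium, giving slow turnover and eroded facial selectivity. The fallback replaces hydroxyl-directed epoxidation by reagent-controlled dioxirane epoxidation after the ether is made. It sets out from 4 and comes back at 7. Mitsunobu coupling of the primary allylic hydroxyl of 4 with 6 (PPh3, DIAD, THF) should give 7-{[(2E,5S)-5-hydroxy-3-methylhex-2-en-1-yl]oxy}-8-methoxy-2H-chromen-2-one F9. Shi epoxidation with the D-fructose-derived ketone (KHSO5, K2CO3 buffer, MeCN–dimethoxymethane–water, 0 °C) should give 7 directly; by the spiro transition-state model this ketone should deliver the (2R,3R)-epoxide of the E-trisubstituted alkene.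

Further compounds
F1 | step 5 | (2E)-5-[(tert-butyldimethylsilyl)oxy]-3-methylpent-2-en-1-ol | CC(C)(C)[Si](C)(C)OCC/C(C)=C/CO
F2 | step 5 | [(2R,3R)-3-{2-[(tert-butyldimethylsilyl)oxy]ethyl}-3-methyloxiran-2-yl]methanol | CC(C)(C)[Si](C)(C)OCC[C@@]1(C)O[C@@H]1CO
F3 | step 5 | 7-{[(2R,3R)-3-{2-[(tert-butyldimethylsilyl)oxy]ethyl}-3-methyloxiran-2-yl]methoxy}-8-methoxy-2H-chromen-2-one | CC(C)(C)[Si](C)(C)OCC[C@@]1(C)O[C@@H]1COc1ccc2ccc(=O)oc2c1OC
F4 | step 5 | 7-{[(2R,3R)-3-(2-hydroxyethyl)-3-methyloxiran-2-yl]methoxy}-8-methoxy-2H-chromen-2-one | OCC[C@@]1(C)O[C@@H]1COc1ccc2ccc(=O)oc2c1OC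
F5 | step 5 | 2-[(2R,3R)-3-{[(8-methoxy-2-oxo-2H-chromen-7-yl)oxy]methyl}-2-methyloxiran-2-yl]acetaldehyde | O=CC[C@@]1(C)O[C@@H]1COc1ccc2ccc(=O)oc2c1OC
F6 | step 5 | ethyl (4S)-4-hydroxy-5-[(2R,3R)-3-{[(8-methoxy-2-oxo-2H-chromen-7-yl)oxy]methyl}-2-methyloxiran-2-yl]-2-methylidenepentanoate | CCOC(=O)C(=C)C[C@H](O)C[C@@]1(C)O[C@@H]1COc1ccc2ccc(=O)oc2c1OC
F7 | step 1 | (2S,4E)-5-iodo-4-methylpent-4-en-2-ol | C[C@H](O)C/C(C)=C/I
F8 | step 1 | methyl (2E,5S)-5-hydroxy-3-methylhex-2-enoate | C[C@H](O)C/C(C)=C/C(=O)OC
F9 | step 2 | 7-{[(2E,5S)-5-hydroxy-3-methylhex-2-en-1-yl]oxy}-8-methoxy-2H-chromen-2-one | C[C@H](O)C/C(C)=C/COc1ccc2ccc(=O)oc2c1OC
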